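The C4–C5 bond of the γ-lactone ring is the disconnection on which everything rests. Ring carbons C2 (carbonyl), C3 (oxygen-bearing), C4 (methylene) and C5 (oxygen-bearing, carrying the benzyl group) together spell a 4-hydroxy-2-oxo acid, the adduct of pyruvate and phenylacetaldehyde. An R-selective pyruvate aldolase joins sodium pyruvate 1 and phenylacetaldehyde 2 in one operation, making that bond and the C5 carbinol centre without closing a ring; the precursor is simply the two achiral, purchased partners. Enzymatic reduction of the remaining ketone (future C3), acid lactonisation to the trans-hydroxylactone and veratroylation finish the target.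

Key step: step 1

Remarks on the chemistry:
- The target is read as the (3R,5R)-lactone, with the acyloxy and benzyl groups trans. In open-chain numbering this is a 4R aldol adduct and a 2R carbinol (a syn-2,4-diol).
- Both enzymes are taken from known families by a small activity and selectivity screen.
- The donor is used as its sodium salt and the freshly distilled aldehyde is fed slowly.
- Compound 3 is drawn as the open keto acid although it equilibrates with its cyclic hemiketal in water.

Step 1
Reactants: 1 sodium pyruvate; 2 phenylacetaldehyde
Product: 3 (R)-4-hydroxy-2-oxo-5-phenylpentanoic acid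
Conditions: R-selective pyruvate aldolase (chosen by screening the lysine-dependent hydratase-aldolase and the metal-dependent 2-keto-3-deoxy-L-rhamnonate aldolase families; MgCl2 added for a metal-dependent enzyme), triethanolamine buffer pH 7.5, 5–10% DMSO, 25 °C, 2 (1.2 equiv) fed slowly; ultrafiltration, MTBE wash, 1 M HCl to pH 2.5 at 0 °C, EtOAc extraction, used at once
Reagents that add atoms: none
Why: The aldolase turns pyruvate into an enzyme-bound nucleophile (a lysine enamine or a metal-chelated enolate, depending on the family), which adds to the carbonyl of 2 held in the active site, and release gives the open-chain adduct. The closest known reaction type is the pyruvate-aldolase addition to non-natural aliphatic and arylaliphatic aldehydes. No ring is closed. The one new stereocentre (C4 of the acid, C5 of the later lactone) is set by the active site, which exposes a single face of the aldehyde to the bound donor; neither substrate has a stereocentre, so control rests on the catalyst alone and the R sense is secured by choosing the family member of the right facial preference. The step needs enantioface selectivity and cross- over self-aldol chemoselectivity: only pyruvate is activated as donor, and neutral pH with slow feeding should keep the enolisable aldehyde from self-condensing or inactivating the protein. Removing the enzyme before the acidic work-up should prevent retro-aldol erosion of the adduct.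

Step 2
Reactants: 3 (R)-4-hydroxy-2-oxo-5-phenylpentanoic acid
Product: 5 (3R,5R)-5-benzyl-3-hydroxydihydrofuran-2(3H)-one, via dihydroxy acid 4 (not isolated)
Conditions: NaOH to pH 7.0, 2R-selective NADH-dependent D-2-hydroxy acid dehydrogenase (D-2-hydroxyisocaproate or D-lactate dehydrogenase type, chosen by screening), NAD+ (cat.), formate dehydrogenase, HCO2Na, sodium phosphate buffer, 30 °C; then 2 M HCl to pH 1, EtOAc; TsOH (cat.), toluene, 50 °C
Reagents that add atoms: none
Why: Enzymatic carbonyl reduction by a D-specific 2-hydroxy acid dehydrogenase delivers hydride to one face of the 2-oxo group under active-site control (made irreversible by the formate dehydrogenase couple), which should set C2 as R whatever the C4 centre, and the γ-hydroxy acid then closes by acid-catalysed 5-exo-trig lactonisation, which touches neither stereocentre and gives the trans ring.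

Step 3
Reactants: 5 (3R,5R)-5-benzyl-3-hydroxydihydrofuran-2(3H)-one; 6 3,4-dimethoxybenzoyl chloride
Product: 7 Trichoderolide F, (3R,5R)-5-benzyl-2-oxotetrahydrofuran-3-yl 3,4-dimethoxybenzoate
Conditions: pyridine (2 equiv), DMAP (cat.), CH2Cl2, 0 °C to rt
Reagents that add atoms: none
Why: DMAP-catalysed acylation (nucleophilic acyl substitution) of the secondary alcohol by the aroyl chloride forms the ester at oxygen with retention at C3, and the mild base at low temperature should leave the α-acyloxy lactone unepimerised.

Compound list
1 | sodium pyruvate | CC(=O)C(=O)[O-].[Na+] | starting material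
2 | phenylacetaldehyde | O=CCc1ccccc1 | starting material
3 | (R)-4-hydroxy-2-oxo-5-phenylpentanoic acid | OC(=O)C(=O)C[C@@H](Cc1ccccc1)O | intermediate
4 | (2R,4R)-2,4-dihydroxy-5-phenylpentanoic acid (formed in the flask, not isolated) | O[C@@H](C(=O)O)C[C@@H](Cc1ccccc1)O | intermediate
5 | (3R,5R)-5-benzyl-3-hydroxydihydrofuran-2(3H)-one (trans) | O[C@@H]1C[C@@H](Cc2ccccc2)OC1=O | intermediate
6 | 3,4-dimethoxybenzoyl chloride | COc1ccc(C(=O)Cl)cc1OC | starting material
7 | Trichoderolide F, (3R,5R)-5-benzyl-2-oxotetrahydrofuran-3-yl 3,4-dimethoxybenzoate | COc1ccc(C(=O)O[C@@H]2C[C@@H](Cc3ccccc3)OC2=O)cc1OC | target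

Total step count: 3. Longest linear sequence: 3 steps.

Steps most likely to fail

Step 1. The hydrophobic, enolisable aldehyde may inactivate the aldolase or be turned over slowly, so that conversion stalls, or the facial selectivity may be insufficient. The fallback sets out from phenylacetaldehyde 2 and comes back at hydroxylactone 5.
- Asymmetric allylboration with the B-allyldiisopinocampheylborane antipode made from (+)-α-pinene (Et2O, −78 °C; NaOH, H2O2) is expected to add to the si face and give (S)-1-phenylpent-4-en-2-ol F1. This has the spatial arrangement needed at C5; the descriptor differs only through the priority rules.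
- Hydroboration–oxidation (9-BBN, THF; NaOH, H2O2) should give (S)-5-phenylpentane-1,4-diol F2.
- Oxidative lactonisation with TEMPO and PhI(OAc)2 in CH2Cl2 should give (S)-5-benzyldihydrofuran-2(3H)-one F3.
- Enolate hydroxylation (KN(SiMe3)2, THF, −78 °C, then 2-(phenylsulfonyl)-3-phenyloxaziridine) should place the hydroxyl anti to the benzyl group and so deliver the trans lactone 5.

Step 2. The reductase may fail to accept the 4-substituted keto acid, which rests largely as its cyclic hemiketal, or may show incomplete face selectivity at C2. The fallback sets out from keto acid 3 and comes back at hydroxylactone 5.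
- Carboxylate alkylation (MeI, KHCO3, DMF, rt) should give methyl (R)-4-hydroxy-2-oxo-5-phenylpentanoate F4.
- Narasaka–Prasad reduction (Et2BOMe, NaBH4, THF/MeOH, −78 °C) ties the C4 oxygen and the C2 carbonyl into a boron chelate and delivers hydride from outside. It should give the syn-diol methyl (2R,4R)-2,4-dihydroxy-5-phenylpentanoate F5.
- Acid-catalysed lactonisation (TsOH, toluene, 50 °C) then gives 5.

Step 3. Basic acylation may cause partial epimerisation at C3 or acylative opening of the lactone. The fallback activates the alcohol instead of the acid; it sets out from keto acid 3 and comes back at target 7.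
- Cyclodehydration (TsOH, toluene, Dean–Stark) should give (R)-5-benzyl-3-hydroxyfuran-2(5H)-one F6.
- Hydrogenation (H2, Rh/Al2O3, EtOAc) should add hydrogen to the face away from the benzyl group and give the cis alcohol (3S,5R)-5-benzyl-3-hydroxydihydrofuran-2(3H)-one F7.
- Mitsunobu esterification with 3,4-dimethoxybenzoic acid (PPh3, DIAD, THF, 0 °C to rt) inverts C3 and should give 7 directly under neutral conditions.

Further compounds
F1 | step 1 | (S)-1-phenylpent-4-en-2-ol | C=CC[C@@H](Cc1ccccc1)O
F2 | step 1 | (S)-5-phenylpentane-1,4-diol | OCCC[C@@H](Cc1ccccc1)O
F3 | step 1 | (S)-5-benzyldihydrofuran-2(3H)-one | O=C1CC[C@@H](Cc2ccccc2)O1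
F4 | step 2 | methyl (R)-4-hydroxy-2-oxo-5-phenylpentanoate | COC(=O)C(=O)C[C@@H](Cc1ccccc1)O
F5 | step 2 | methyl (2R,4R)-2,4-dihydroxy-5-phenylpentanoate | COC(=O)[C@H](O)C[C@@H](Cc1ccccc1)O
F6 | step 3 | (R)-5-benzyl-3-hydroxyfuran-2(5H)-one | OC1=C[C@@H](Cc2ccccc2)OC1=O
F7 | step 3 | (3S,5R)-5-benzyl-3-hydroxydihydrofuran-2(3H)-one | O[C@H]1C[C@@H](Cc2ccccc2)OC1=O
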